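**Assumption:** the target SMILES has no stereocentre and the 2-arylbenzofuran axis is not configurationally stable, so the compound is achiral and no stereocontrol is needed.

## Retrosynthetic overview

1. Pyran ring last: acid-mediated hydroalkoxylation of one of two equivalent prenyl/phenol pairs on ring B.
2. The 1,1-dimethylallyl group at C7 comes from an aromatic Claisen rearrangement of a 6-O-prenyl benzofuran.
3. Furan ring: cyclodehydration of an α-aryl ketone whose C3–C3a bond is made by photostimulated SRN1 coupling of an aryl radical with a ketone enolate (key step).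
4. Both aryl partners come from resorcinol bis-MOM ether. The iodide partner uses ortho-lithiation/iodination, Ir C–H borylation/oxidation and O-prenylation. The ketone partner uses dibromination, lithiation between the bromines/acetylation and twofold Negishi prenylation.
5. Ring order: two benzene rings (from resorcinol) → furan → pyran.

## Route

**Step 1**
Reactants: 1 resorcinol
Product: 2 1,3-bis(methoxymethoxy)benzene
Conditions: MOMCl (2.4 equiv), NaH, DMF, 0 °C → rt
Reagents that add atoms: chloromethyl methyl ether, COCCl
Why: Williamson-type O-alkylation of both phenols; MOM directs lithiation, survives Ir, LDA, organozinc and enolate chemistry, and is removed later by mild acid.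

**Step 2**
Reactants: 2
Product: 3 2-iodo-1,3-bis(methoxymethoxy)benzene
Conditions: n-BuLi (1.1 equiv), THF, 0 °C, 1 h; then I2, −78 °C → rt
Reagents that add atoms: iodine, II
Why: Directed ortho-metalation at the carbon flanked by two OMOM groups, then iodine quench.

**Step 3**
Reactants: 3
Product: 4 4-iodo-3,5-bis(methoxymethoxy)phenol
Conditions: [Ir(OMe)(cod)]2 (1.5 mol %), dtbpy (3 mol %), B2pin2 (0.8 equiv), THF, 70 °C; then 30 % H2O2, aq NaOH, 0 °C (one pot)
Reagents that add atoms: hydrogen peroxide, OO (the phenol oxygen); bis(pinacolato)diboron, CC1(C)OB(OC1(C)C)B1OC(C)(C)C(C)(C)O1 (boron is transient and lost on oxidation)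
Why: Sterically controlled Ir-catalysed C–H borylation hits only C5, the one C–H with no ortho substituent (aryl iodides are tolerated); boronate oxidation gives the phenol para to iodine.

**Step 4**
Reactants: 4; 5 prenyl bromide (1-bromo-3-methylbut-2-ene)
Product: 6 2-iodo-1,3-bis(methoxymethoxy)-5-[(3-methylbut-2-en-1-yl)oxy]benzene
Conditions: K2CO3, acetone, 50 °C
Reagents that add atoms: none (beyond 5)
Why: Williamson etherification of the only free phenol; the prenyloxy group is para to iodine, so the later aryl radical cannot cyclise onto it.

**Step 5**
Reactants: 2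
Product: 7 1,5-dibromo-2,4-bis(methoxymethoxy)benzene
Conditions: NBS (2.05 equiv), MeCN, 0 °C → rt
Reagents that add atoms: N-bromosuccinimide, O=C1CCC(=O)N1Br
Why: Electrophilic aromatic substitution at the two positions ortho/para to the OMOM groups; the position between the two OMOM groups is the most hindered and stays free.

**Step 6**
Reactants: 7; 8 N-methoxy-N-methylacetamide
Product: 9 1-[2,6-dibromo-3,5-bis(methoxymethoxy)phenyl]ethan-1-one
Conditions: LDA (1.1 equiv), THF, −78 °C, 1 h; then 8, −78 → −40 °C; aq NH4Cl
Reagents that add atoms: none (beyond 8)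
Why: Deprotonation at the most acidic C–H, between the two bromines (an amide base gives no Br/Li exchange and no OMOM-directed lithiation at −78 °C), then Weinreb acylation to the methyl ketone.

**Step 7**
Reactants: 9; 5 prenyl bromide
Product: 10 1-[3,5-bis(methoxymethoxy)-2,6-bis(3-methylbut-2-en-1-yl)phenyl]ethan-1-one
Conditions: 5 (3.5 equiv), Zn dust, LiCl, THF, rt (prenylzinc bromide in situ); then 9, Pd(OAc)2 (5 mol %), CPhos (10 mol %), THF, rt → 40 °C
Reagents that add atoms: none (beyond 5)
Why: Twofold linear-selective Negishi coupling of an allylzinc halide. The di-ortho-substituted acetyl group is twisted perpendicular to the ring and shielded on both faces, so γ-attack of prenylzinc on the carbonyl should not compete.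

**Step 8 (key step)**
Reactants: 6; 10
Product: 11 2-[2,6-bis(methoxymethoxy)-4-(3-methylbut-2-en-1-yloxy)phenyl]-1-[3,5-bis(methoxymethoxy)-2,6-bis(3-methylbut-2-en-1-yl)phenyl]ethan-1-one
Conditions: 10 (2.2 equiv), KOtBu (2.1 equiv), degassed DMSO, rt; then 6 (1.0 equiv), hν (365 nm), 1–2 h; aq NH4Cl; excess 10 recovered
Reagents that add atoms: none
Why: Photostimulated SRN1 α-arylation of a ketone enolate. Electron transfer to 6 gives the aryl radical, which couples at the unhindered enolate CH2, and the product radical anion carries the chain. Aryne formation is impossible (no ortho H), and no free alkoxide is present to isomerise the prenyl groups.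

**Step 9**
Reactants: 11
Product: 12 2-[3,5-dihydroxy-2,6-bis(3-methylbut-2-en-1-yl)phenyl]-6-(3-methylbut-2-en-1-yloxy)-1-benzofuran-4-ol
Conditions: 3 M aq HCl, MeOH/THF, 45 °C
Reagents that add atoms: none
Why: Acetal hydrolysis frees four phenols, and one of the two equivalent ortho phenols of ring A adds to the ketone and dehydrates to the benzofuran (cyclodehydration). Ring A is symmetric, so only one benzofuran can form. MOM cleaves via an oxocarbenium ion and should go much faster than ionisation of the aryl prenyl ether or protonation of the prenyl alkenes.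

**Step 10**
Reactants: 12
Product: 13 2-[3,5-dihydroxy-2,6-bis(3-methylbut-2-en-1-yl)phenyl]-7-(2-methylbut-3-en-2-yl)-1-benzofuran-4,6-diol
Conditions: N,N-diethylaniline, degassed, 165 °C, 2–3 h
Reagents that add atoms: none
Why: Aromatic Claisen rearrangement ([3,3]) of the 6-O-prenyl ether. It should go to C7 across the C6–C7 bond, which has the higher π-bond order in benzofuran (as for 7-prenyloxycoumarins going to C8). The para position (C3a) is blocked and C5 is flanked by the 4-OH.

**Step 11**
Reactants: 13
Product: 14 Artopetelin C
Conditions: p-TsOH·H2O (0.2 equiv), toluene, 40 °C, stopped at about 50–60 % conversion; recovered 13 recycled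
Reagents that add atoms: none
Why: Markovnikov protonation of a trisubstituted prenyl alkene gives a tertiary cation that the adjacent phenol traps (6-endo hydroalkoxylation) to form the 2,2-dimethylchroman. The two prenyl/OH pairs are equivalent, so mono-cyclisation gives a single constitution, but the yield is statistical (about 45–50 % maximum per pass). The monosubstituted vinyl of the 1,1-dimethylallyl group would need a secondary cation and should stay intact.

## Compound list

1 | resorcinol | Oc1cccc(O)c1 | starting material
2 | 1,3-bis(methoxymethoxy)benzene | COCOc1cccc(OCOC)c1 | intermediate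
3 | 2-iodo-1,3-bis(methoxymethoxy)benzene | COCOc1cccc(OCOC)c1I | intermediate
4 | 4-iodo-3,5-bis(methoxymethoxy)phenol | COCOc1cc(O)cc(OCOC)c1I | intermediate
5 | prenyl bromide (1-bromo-3-methylbut-2-ene) | CC(C)=CCBr | starting material
6 | 2-iodo-1,3-bis(methoxymethoxy)-5-(prenyloxy)benzene | COCOc1cc(OCC=C(C)C)cc(OCOC)c1I | intermediate
7 | 1,5-dibromo-2,4-bis(methoxymethoxy)benzene | COCOc1cc(OCOC)c(Br)cc1Br | intermediate
8 | N-methoxy-N-methylacetamide | CC(=O)N(C)OC | starting material
9 | 1-[2,6-dibromo-3,5-bis(methoxymethoxy)phenyl]ethanone | CC(=O)c1c(Br)c(OCOC)cc(OCOC)c1Br | intermediate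
10 | 1-[3,5-bis(methoxymethoxy)-2,6-diprenylphenyl]ethanone | CC(=O)c1c(CC=C(C)C)c(OCOC)cc(OCOC)c1CC=C(C)C | intermediate
11 | α-aryl ketone from the SRN1 coupling | COCOc1cc(OCC=C(C)C)cc(OCOC)c1CC(=O)c1c(CC=C(C)C)c(OCOC)cc(OCOC)c1CC=C(C)C | intermediate
12 | 2-(3,5-dihydroxy-2,6-diprenylphenyl)-6-(prenyloxy)benzofuran-4-ol | CC(C)=CCOc1cc(O)c2cc(-c3c(CC=C(C)C)c(O)cc(O)c3CC=C(C)C)oc2c1 | intermediate
13 | 2-(3,5-dihydroxy-2,6-diprenylphenyl)-7-(1,1-dimethylallyl)benzofuran-4,6-diol | C=CC(C)(C)c1c(O)cc(O)c2cc(-c3c(CC=C(C)C)c(O)cc(O)c3CC=C(C)C)oc12 | intermediate
14 | Artopetelin C (achiral) | C=CC(C)(C)c1c(O)cc(O)c2cc(-c3c(CC=C(C)C)c(O)cc4c3CCC(C)(C)O4)oc12 | target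

## Summary

Total steps: 11.
Longest linear sequence: 8 (steps 1→2→3→4→8→9→10→11; the ketone branch 1→5→6→7→8→9→10→11 is also 8).

Three steps most likely to fail, each with a fallback:

1. **Step 8 (SRN1 coupling).** The chain may initiate poorly with this hindered aryl-ketone enolate, or the aryl radical may be reduced to the arene. Fallback: convert 10 to its trimethylsilyl enol ether and add the aryl radical to it as a neutral acceptor, generating the radical from 6 by halogen-atom transfer or photoredox reduction, with oxidation and desilylation giving 11.
2. **Step 10 (late Claisen).** Some C5 rearrangement or thermal cyclisation of the product onto the 6-OH is possible. Fallback: fix the 1,1-dimethylallyl group before the union. Ortho-iodinate 3,5-bis(methoxymethoxy)phenol, O-prenylate, run the Claisen into the only free ortho site, MOM-protect the phenol, and use that iodide in the SRN1 step (one step longer).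
3. **Step 7 (twofold Negishi on the hindered dibromo ketone).** Coupling may be incomplete or the organozinc may attack the carbonyl. Fallback: quench lithiated 7 with acetaldehyde instead of 8, silylate the carbinol, install both prenyl groups by twofold Br/Li exchange and copper-mediated alkylation with prenyl bromide, then desilylate and oxidise to 10.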